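The data are simulated with made-up constants.

The target and the isomer of the product climb together in both earlier runs, so what you want for the new flask is how their ratio moves with time.

| setting | elm | larch | flask |
|---|---|---|---|
| substrate | 0.10 M | 0.10 M | 0.10 M |
| partner | 0.70 equiv | 1.6 equiv | 1.05 equiv |
| remark | run made earlier | run made earlier |  |
| time |  |  | 3.0 d |

- elm (time / d: target / %, isomer of the product / %): 0.333: 5.3, 3.8; 0.833: 12.1, 3.8; 1.67: 17.5, 8.7; 2.50: 18.2, 9.0
- larch (time / d: target / %, isomer of the product / %): 0.625: 18.6, 8.9; 1.25: 27.2, 11.2; 1.67: 32.1, 15.3; 2.50: 36.2, 17.4

(standard deviation of a reading: 1 percentage point)

- the numbers in the tables scatter with a standard deviation of 1 percentage point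
- a reading or a percentage of target counts all its forms, free or not

* ratio of target to isomer of the product at 80 min
* ratio of target to isomer of the product at 10 h
* ratio of target to isomer of the product at 3.0 d

Take as yardstick R = 2.08, the late ratio, target over isomer of the product at the last larch reading, taken at 2.50 d. The elm run reads 2.02 at that same time, with 0.70 equiv of partner against 1.6 equiv, so these two readings show no effect of loading.

Two versions of the flask can be solved in the head. If the two products form side by side, with a fixed selectivity factor, the ratio is R at every time. If target turns into isomer in series, then early on target grows with time and isomer with its square, so the ratio falls as one over time. Joined to R at 2.50 d, this gives roughly 93.6 at 80 min, 12.5 at 10 h and 1.73 at 3.0 d.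

A flask that mixes direct and delayed formation lies between these ends. The first larch ratio, 2.09 at 0.625 d, sits near the side-by-side end, far under the series value of 8.32. But 80 min comes before every reading, so my own reckoning expects a ratio above R there, falling to slightly under R at 3.0 d.

The forecast differs: reading “two parallel channels with a fixed branching ratio”, it gave 2.1 at 80 min, 2.1 at 10 h and 2.1 at 3.0 d.

The flask gives 5.94, 2.95 and 1.80 at these times, each between its two ends .

    partner + target → over-reaction product (k = 0.00246 /M/min)
    partner + other conformer → isomer of the product (k = 0.00777 /M/min)
    substrate + partner ⇌ target (K = 11.0 /M, k = 0.00258 /M/min)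
    crystals ⇌ target, rate k4*(cs4 - [target]) while solid is left; crystals form when [target] > cs4 (solubility = 13.0 mM, k = 0.196 /min)
    substrate ⇌ other conformer (K = 0.110, k = 0.00220 /min)

Isomer forms from the other conformer, and the flask still stands at 1.80 at 3.0 d because of two things acting together, the return of other conformer to substrate and the hour of the reading: without that return the flask gives 0.0356, and read ten times later it gives 0.0819. The neighbour flask with 2.60 equiv of partner lies above R and under the series end at the first two times, with 5.97 at 80 min and 2.89 at 10 h , but at 3.0 d it falls under the series end of 1.73, to 1.67.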